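(The readings were computed with constants of no real substance; noise was put on by code.)

Which set-up should you run next: the closed flask, a steady feed of starting material, a steady feed of partner, or the stirred tank?

in all of them: protic impurity 21.5 mM

|  | starting material | partner | remark | time |
|---|---|---|---|---|
| alpha | 43 mM | 0.95 equiv | run made earlier |  |
| beta | 43 mM | 0.64 equiv | run made earlier |  |
| delta | 43 mM | 1.4 equiv | run made earlier |  |
| dusk | 43 mM | 0.950 equiv | everything together in a closed stirred flask, run for 80 min | 80 min |
| midnight | 43 mM (fed, over 64.0 min) | 0.950 equiv | all but starting material at the start; starting material goes in evenly over 64.0 min, the run ends at 80 min | 80 min |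
| autumn | 43 mM | 0.950 equiv | one stirred flow tank at steady state, fed with the mixture as stated, mean residence time 80 min |  |
| noon | 43 mM | 0.950 equiv (fed, over 64.0 min) | all but partner at the start; partner goes in evenly over 64.0 min, the run ends at 80 min | 80 min |

- alpha (time / min: target / %): 3.00: 39; 10.0: 64; 15.0: 65; 25.0: 65; 40.0: 67; 50.0: 67
- beta (time / min: target / %): 4.00: 46; 12.0: 67; 25.0: 63; 40.0: 66; 50.0: 63; 60.0: 62
- delta (time / min: target / %): 5.00: 51; 8.00: 60; 15.0: 65; 25.0: 62; 40.0: 66; 60.0: 65

(standard deviation of a reading: 2 percentage points)

- the stated concentrations are those of everything mixed, before any reaction; amounts are the same in each set-up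
- the numbers in the tables scatter by 2 percentage points (one standard deviation)
- steps that have been proposed: partner + protic impurity -> quenched reagent; starting material <-> intermediate A; intermediate B -> side product B; starting material -> intermediate B; starting material -> side product A; intermediate B -> target
- the feed brings no volume worth counting
- the earlier runs were made in a closed, stirred flask

- the set-up with the highest amount of target at the outlet or at the end, in percent of the starting material put in ("none" if the first two lie within 2 percentage points) (dusk / midnight / autumn / noon / none)
- amount of target at the outlet or at the end, in percent of the starting material put in, dusk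
- amount of target at the outlet or at the end, in percent of the starting material put in, midnight
- amount of target at the outlet or at the end, in percent of the starting material put in, autumn
- amount of target at the outlet or at the end, in percent of the starting material put in, noon

Read two things from the earlier runs. First average the last reading of each run, which gives a plateau of target. These readings are 67 %, 62 % and 65 %, at 0.95 equiv, 0.64 equiv and 1.4 equiv of partner.

  plateau = 64.7 % of the charge

Then use the first reading of each run to find how fast the target approaches that plateau.

  alpha: 3.00 min / ln(plateau / (plateau − 39 %)) = 3.25 min
  beta: 3.22 min
  delta: 3.22 min

Call this the rise time, the time in which the gap to the plateau shrinks to about a third; it is the usual time constant. Now measure each set-up in rise times.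

  dusk: 80 min = 24.6 rise times, so expect the plateau
  midnight: the last drop gets 4.93 rise times, and 0.724 % of that drop's gap stays open
  autumn: plateau × 80 min / (80 min + rise) = 62.1 %

Autumn comes out lower than the plateau by 2.6 percentage points, because the rise time is 4.06 % of its residence time. Count noon at the plateau too, though this is a bet: noon starts without partner, and midnight thins the starting material below 43 mM, and no earlier run tested either. A fed flask falling more than 2 points below dusk would overturn this reckoning. Until then, charge everything together as in dusk and leave the pump out.

The forecast gives 65 % for dusk, 65 % for midnight, 62 % for autumn, 65 % for noon and best none, holding that “the partner, and its quench by the impurity, does not affect rate or selectivity”.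

The flask gives 64.6 % in dusk, 64.6 % in midnight, 62.2 % in autumn and 64.6 % in noon, so best is none.

    partner + protic impurity → quenched reagent (k = 0.0470 M⁻¹ s⁻¹)
    starting material ⇌ intermediate A (K = 0.460, k = 0.00250 s⁻¹)
    intermediate B → side product B (k = 0.00130 s⁻¹)
    starting material → intermediate B (k = 0.0260 s⁻¹)
    starting material → side product A (k = 0.00700 s⁻¹)
    intermediate B → target (k = 0.00590 s⁻¹)

Midnight matches dusk at 64.6 %, although its highest starting material was 0.789 % of the charge. Noon's 80 min is 24.6 rise times, and it reads 64.6 %. Leaving noon longer makes no difference: at 800 min, which is 246 rise times, it reads 64.6 %.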